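**Retrosynthetic overview**
- The only disconnection is the aryl–cyclohexenyl bond ortho to one phenol OH. It is cut back to magnolol 1 and the unoxidised hydrocarbon diene (S)-(+)-α-phellandrene 2, not to a pre-oxidised terpenol.
- Protonating 2 at the diene terminus remote from the stereocentre gives the (S)-piperityl (p-menth-1-en-3-yl) allyl cation 3. This is the cation terpene cyclases reach on the way to the phellandrenes.
- Capture of 3 by the one activated free position of 1 (ortho to OH; para is blocked by allyl), anti to the isopropyl group, gives the target 4. C6′ comes from the chiral pool and C1′ is set by substrate control.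
- No ring is built. The biaryl arrives joined in 1 (nature's oxidative chavicol dimer) and the cyclohexene ring arrives intact in 2; only its C=C position is reset.

Assumption: magnolol (98 %, Magnolia bark extract) and (S)-(+)-α-phellandrene (dill- or elemi-derived, ee checked by chiral GC) are both bought; β-phellandrene in 2 is harmless because it protonates to the same cation 3.

**Step 1**
Reactants: 1 magnolol; 2 (S)-(+)-α-phellandrene
Product: 4 piperitylmagnolol [5,5′-diallyl-3-((1S,6S)-3-methyl-6-isopropylcyclohex-2-en-1-yl)biphenyl-2,2′-diol; aryl and isopropyl trans], via (S)-piperityl cation 3 (not isolated)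
Conditions: p-toluenesulfonic acid monohydrate (TsOH·H2O, 10 mol %), CH2Cl2/(CF3)2CHOH 4:1, 0 °C; 2 (1.0 equiv) added over 4 h to 1 (3.0 equiv, 0.5 M); aq. NaHCO3 quench once 2 is consumed; excess 1 recovered on silica
Reagents that add atoms: none
Why: Brønsted-acid-catalysed hydroarylation of a 1,3-diene (Friedel–Crafts allylic alkylation, a pure addition with no by-product), in which the proton adds to C1 of 2 to give the tertiary/secondary allyl cation 3 without touching the isopropyl-bearing stereocentre, and the free ortho position of 1 attacks the secondary terminus anti to the adjacent isopropyl group, setting the new benzylic centre as (1′S) trans to (6′S), while the terminal allyl groups are too weakly nucleophilic to compete at 0 °C and the excess of 1 with slow addition of 2 holds back bis-alkylation and terpene self-alkylation.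

**Compound list**
1 | magnolol, 5,5′-diallylbiphenyl-2,2′-diol | C=CCc1ccc(O)c(-c2cc(CC=C)ccc2O)c1 | starting material
2 | (S)-(+)-α-phellandrene, (5S)-2-methyl-5-isopropylcyclohexa-1,3-diene | CC1=CC[C@H](C=C1)C(C)C | starting material
3 | (S)-piperityl cation, 3-methyl-6-isopropylcyclohex-2-en-1-ylium (allyl cation, tosylate counter-ion; isopropyl-bearing centre arranged as in 2) | [CH+]1C=C(C)CC[C@H]1C(C)C | intermediate
4 | piperitylmagnolol, 5,5′-diallyl-3-[(1S,6S)-3-methyl-6-isopropylcyclohex-2-en-1-yl]biphenyl-2,2′-diol | C=CCc1ccc(O)c(-c2cc(CC=C)cc([C@@H]3C=C(C)CC[C@H]3C(C)C)c2O)c1 | target

**Totals**
Total step count: 1. Longest linear sequence: 1.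

**Steps most likely to fail**
The route has a single step, so it is the only entry.

Step 1. Three things can go wrong:
- **Terpene self-reaction.** Cation 3 may be trapped faster by free diene than by the moderately nucleophilic phenol ring, giving terpene dimers and a poor mass balance.
- **Loss of ee.** Reversible loss of the proton next to the isopropyl group gives achiral α-terpinene, which re-protonates to racemic 3.
- **Over-reaction.** Statistical bis-alkylation of 1, and on prolonged acid contact addition of the ortho OH across the ring alkene of 4 to give a bridged ether.

Fallback (sets out from 2, returns at 4): the diene is first converted completely into a covalent cation precursor, so that no free diene is present when the cation forms. Compound 2 is treated with dry HCl (1.05 equiv, 4 M in dioxane) in CH2Cl2 at −30 °C to give trans-piperityl chloride F1 by diene hydrochlorination. F1 is used as the crude mixture of allylic isomers, since all of them ionise to 3. The cold solution of F1 is then added to 1 (3 equiv) and ZnCl2·OEt2 (20 mol %) in CH2Cl2 at −40 °C. Lewis-acid ionisation of the C–Cl bond regenerates 3 at a low stationary concentration, with the chloride as a dormant reservoir. Ortho attack of 1 anti to the isopropyl group then gives 4 with loss of HCl. The low temperature also slows the α-terpinene pathway and the cyclisation of 4.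

**Further compounds**
F1 | step 1 | trans-piperityl chloride, (3S,4S)-3-chloro-1-methyl-4-isopropylcyclohex-1-ene | Cl[C@@H]1C=C(C)CC[C@H]1C(C)C
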